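**Strategy.** The cyclohexane ring (C1 acetoxy carbon, C2 CMe2, C3 side-chain CH, C4 methyl carbinol, C5 and C6 CH2) is disconnected at C2–C3 and C4–C5. Its 1,4-dioxygenation (C1, C4) next to the gem-dimethyl carbon maps onto a catalytic enantioselective Diels–Alder reaction: a 2-silyloxydiene (C5=C6–C1(OSi)=C2) whose nucleophilic terminus is the CMe2 carbon adds to an enal that already carries the complete side chain, its carbinol centre bought as (R)-linalool. The catalyst sets C3; the formyl group is then excised to the C4 ketone, and C4 (methyl addition) and C1 (hydride) are relayed from C3. Mitsunobu etherification with umbelliferone and acetylation finish the synthesis.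

Key step: step 5

Assumption: (R)-(−)-linalool of high enantiomeric purity and stabilised 4-methylpent-1-en-3-one are taken as purchasable; the side-chain carbinol configuration of the target corresponds to (R)-linalool.

Remark: the CIP descriptor of the side-chain-bearing ring carbon is R in 8 and 9 and S from 10 onwards; this is a priority change only, the geometry is unchanged.

Step 1
Reactants: 1 (R)-(−)-linalool, (3R)-3,7-dimethylocta-1,6-dien-3-ol
Product: 2 (3R)-3,7-dimethyloct-6-ene-1,3-diol
Conditions: 9-BBN (2.2 equiv), THF, 0 °C to rt; then NaOH, H2O2, 0 °C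
Reagents that add atoms: hydrogen peroxide, OO
Why: Anti-Markovnikov hydroboration–oxidation: 9-BBN adds to the monosubstituted vinyl group much faster than to the trisubstituted alkene, and the existing carbinol stereocentre is not involved.

Step 2
Reactants: 2 (3R)-3,7-dimethyloct-6-ene-1,3-diol
Product: 3 (3R)-3,7-dimethyl-1,3-bis(triethylsilyloxy)oct-6-ene
Conditions: TESOTf (2.5 equiv), 2,6-lutidine, CH2Cl2, −78 to 0 °C
Reagents that add atoms: triethylsilyl triflate, CC[Si](CC)(CC)OS(=O)(=O)C(F)(F)F
Why: Silylation with a silyl triflate caps the primary and the tertiary hydroxyl in one operation, which later prevents oxa-Michael closure of the tertiary alcohol onto the enal and keeps protic groups away from the Lewis acid of step 5.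

Step 3
Reactants: 3 (3R)-3,7-dimethyl-1,3-bis(triethylsilyloxy)oct-6-ene; 4 (E)-crotonaldehyde
Product: 5 (2E,6R)-6-methyl-6,8-bis(triethylsilyloxy)oct-2-enal
Conditions: 4 (5 equiv), second-generation Hoveyda–Grubbs catalyst (5 mol%), CH2Cl2, 40 °C
Reagents that add atoms: none
Why: Olefin cross-metathesis of the prenyl-type terminus with the enal partner, driven by loss of volatile 2-methylbut-2-ene, should give the thermodynamically favoured E enal; no stereocentre is formed.

Step 4
Reactants: 6 4-methylpent-1-en-3-one (isopropyl vinyl ketone)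
Product: 7 triisopropyl[(4-methylpenta-1,3-dien-3-yl)oxy]silane
Conditions: TIPSOTf (1.1 equiv), Et3N (1.5 equiv), Et2O, 0 °C to rt
Reagents that add atoms: triisopropylsilyl triflate, CC(C)[Si](OS(=O)(=O)C(F)(F)F)(C(C)C)C(C)C
Why: Soft enolisation and O-silylation (silyl dienol ether formation): the isopropyl methine is the only enolisable position, so the cross-conjugated 2-silyloxydiene should form as a single regioisomer.

Step 5
Reactants: 5 (2E,6R)-6-methyl-6,8-bis(triethylsilyloxy)oct-2-enal; 7 triisopropyl[(4-methylpenta-1,3-dien-3-yl)oxy]silane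
Product: 8 (1S,6R)-5,5-dimethyl-6-[(3R)-3-methyl-3,5-bis(triethylsilyloxy)pentyl]-4-(triisopropylsilyloxy)cyclohex-3-ene-1-carbaldehyde (formyl group trans to the side chain)
Conditions: 7 (2 equiv), (R)-3,3-diphenyl-1-(o-tolyl)tetrahydro-1H,3H-pyrrolo[1,2-c][1,3,2]oxazaborole (20 mol%), Tf2NH (16 mol%), CH2Cl2, −78 to −40 °C
Reagents that add atoms: none
Why: The N-protonated oxazaborolidine binds the formyl group of 5 (B–O coordination plus a formyl C–H···O contact) and lowers its LUMO, so that the enol-ether β-carbon of 7 (the CMe2 terminus) attacks the enal β-carbon while the CH2 terminus closes onto the α-carbon, a strongly asynchronous Lewis-acid-catalysed Diels–Alder reaction whose stepwise limit is a Mukaiyama–Michael addition followed by 6-endo-trig Michael closure. The closest known reaction type is the oxazaborolidinium-catalysed enantioselective Diels–Alder reaction of 2-silyloxydienes with α,β-unsaturated aldehydes, together with Lewis-acid-promoted cycloadditions of terminally disubstituted silyloxydienes that create quaternary carbons. The one ring formed, the cyclohexene, is closed in this [4+2] mode, suprafacially on both partners. The side-chain-bearing ring carbon is set by the catalyst, which is expected from the formyl-binding model to shield the Si face of C-3 of the enal so that the diene adds to the Re face; the formyl-bearing carbon follows from the E geometry and is erased in step 6, and the remote carbinol centre of 5 is a spectator. Regioselectivity (quaternary carbon next to the side-chain CH) is secured by the polarisation of the diene by its silyloxy group, and 1,4- over 1,2-addition by the steric shielding of the bound formyl carbon and the low temperature. The diene is used in excess because its gem-dimethyl terminus disfavours the s-cis form.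

Step 6
Reactants: 8 (1S,6R)-5,5-dimethyl-6-[(3R)-3-methyl-3,5-bis(triethylsilyloxy)pentyl]-4-(triisopropylsilyloxy)cyclohex-3-ene-1-carbaldehyde
Product: 10 (6S)-5,5-dimethyl-6-[(3R)-3-methyl-3,5-bis(triethylsilyloxy)pentyl]-4-(triisopropylsilyloxy)cyclohex-3-en-1-one, via morpholine enamine 9 (not isolated)
Conditions: morpholine (1.5 equiv), 4 Å MS, toluene, rt; then O2, hν (visible), tetraphenylporphyrin (cat.), CH2Cl2, −78 °C
Reagents that add atoms: dioxygen, O=O
Why: Enamine formation at the α-branched aldehyde and singlet-oxygen [2+2] addition give a dioxetane that fragments to the ketone and 4-formylmorpholine (oxidative deformylation), the enamine reacting far faster with singlet oxygen than the silyl enol ether and the neutral medium protecting the side-chain-bearing stereocentre, which is now α to a ketone.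

Step 7
Reactants: 10 (6S)-5,5-dimethyl-6-[(3R)-3-methyl-3,5-bis(triethylsilyloxy)pentyl]-4-(triisopropylsilyloxy)cyclohex-3-en-1-one
Product: 11 (1R,6S)-1,5,5-trimethyl-6-[(3R)-3-methyl-3,5-bis(triethylsilyloxy)pentyl]-4-(triisopropylsilyloxy)cyclohex-3-en-1-ol
Conditions: MeLi (3 equiv), CeCl3 (3.3 equiv, anhydrous), THF, −78 °C
Reagents that add atoms: methyllithium, [Li]C
Why: Organocerium 1,2-addition: the weakly basic MeCeCl2 adds to the enolisable ketone from the equatorial direction, away from the axial methyl of the neighbouring CMe2 carbon, so the new methyl becomes equatorial and the hydroxyl axial, cis to the equatorial side chain (substrate control from the centre set in step 5).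

Step 8
Reactants: 11 (1R,6S)-1,5,5-trimethyl-6-[(3R)-3-methyl-3,5-bis(triethylsilyloxy)pentyl]-4-(triisopropylsilyloxy)cyclohex-3-en-1-ol
Product: 12 (3S,4R)-3-[(3R)-3,5-dihydroxy-3-methylpentyl]-4-hydroxy-2,2,4-trimethylcyclohexan-1-one
Conditions: 48% aq. HF, MeCN, 0 °C to rt
Reagents that add atoms: none
Why: Fluoride-mediated desilylation cleaves both triethylsilyl ethers and converts the silyl enol ether into the ketone in one operation; no stereocentre α to the new ketone can epimerise.

Step 9
Reactants: 12 (3S,4R)-3-[(3R)-3,5-dihydroxy-3-methylpentyl]-4-hydroxy-2,2,4-trimethylcyclohexan-1-one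
Product: 13 (1R,2S,4R)-2-[(3R)-3,5-dihydroxy-3-methylpentyl]-1,3,3-trimethylcyclohexane-1,4-diol
Conditions: LiBH(s-Bu)3 (5 equiv), THF, −78 °C; then H2O
Reagents that add atoms: none
Why: Substrate-controlled ketone reduction with a bulky trialkylborohydride: hydride is delivered from the equatorial direction, avoiding the 1,3-diaxial hydrogens, to give the axial alcohol trans to the side chain, as is usual for 2,2-dimethylcyclohexanones.

Step 10
Reactants: 13 (1R,2S,4R)-2-[(3R)-3,5-dihydroxy-3-methylpentyl]-1,3,3-trimethylcyclohexane-1,4-diol; 14 umbelliferone (7-hydroxy-2H-chromen-2-one)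
Product: 15 7-{[(3R)-5-[(1S,3R,6R)-3,6-dihydroxy-2,2,6-trimethylcyclohexyl]-3-hydroxy-3-methylpentyl]oxy}-2H-chromen-2-one
Conditions: PPh3 (1.2 equiv), DIAD (1.2 equiv), THF, 0 °C to rt
Reagents that add atoms: none
Why: Mitsunobu etherification: only the unhindered primary alcohol is activated and displaced by the acidic phenol, the hindered secondary and the two tertiary hydroxyls stay free, and no stereocentre is involved.

Step 11
Reactants: 15 7-{[(3R)-5-[(1S,3R,6R)-3,6-dihydroxy-2,2,6-trimethylcyclohexyl]-3-hydroxy-3-methylpentyl]oxy}-2H-chromen-2-one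
Product: 16 (1R,3S,4R)-4-hydroxy-3-{(3R)-3-hydroxy-3-methyl-5-[(2-oxo-2H-chromen-7-yl)oxy]pentyl}-2,2,4-trimethylcyclohexyl acetate (target)
Conditions: Ac2O (1.5 equiv), pyridine, DMAP (cat.), CH2Cl2, 0 °C to rt
Reagents that add atoms: acetic anhydride, CC(=O)OC(C)=O
Why: Nucleophile-catalysed acylation esterifies the single secondary alcohol, the two tertiary alcohols being too hindered to react under these conditions.

**Compound list**

1 | (R)-(−)-linalool, (3R)-3,7-dimethylocta-1,6-dien-3-ol | C=C[C@](C)(O)CCC=C(C)C | starting material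
2 | (3R)-3,7-dimethyloct-6-ene-1,3-diol | OCC[C@](C)(O)CCC=C(C)C | intermediate
3 | (3R)-3,7-dimethyl-1,3-bis(triethylsilyloxy)oct-6-ene | CC[Si](CC)(CC)OCC[C@](C)(O[Si](CC)(CC)CC)CCC=C(C)C | intermediate
4 | (E)-crotonaldehyde, (2E)-but-2-enal | C/C=C/C=O | starting material
5 | (2E,6R)-6-methyl-6,8-bis(triethylsilyloxy)oct-2-enal | O=C/C=C/CC[C@@](C)(O[Si](CC)(CC)CC)CCO[Si](CC)(CC)CC | intermediate
6 | 4-methylpent-1-en-3-one (isopropyl vinyl ketone) | C=CC(=O)C(C)C | starting material
7 | triisopropyl[(4-methylpenta-1,3-dien-3-yl)oxy]silane | C=CC(O[Si](C(C)C)(C(C)C)C(C)C)=C(C)C | intermediate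
8 | (1S,6R)-5,5-dimethyl-6-[(3R)-3-methyl-3,5-bis(triethylsilyloxy)pentyl]-4-(triisopropylsilyloxy)cyclohex-3-ene-1-carbaldehyde | CC(C)[Si](C(C)C)(C(C)C)OC1=CC[C@H](C=O)[C@@H](CC[C@@](C)(O[Si](CC)(CC)CC)CCO[Si](CC)(CC)CC)C1(C)C | intermediate
9 | 4-{(E)-[(6R)-5,5-dimethyl-6-[(3R)-3-methyl-3,5-bis(triethylsilyloxy)pentyl]-4-(triisopropylsilyloxy)cyclohex-3-en-1-ylidene]methyl}morpholine | CC(C)[Si](C(C)C)(C(C)C)OC1=CC/C(=C\N2CCOCC2)[C@@H](CC[C@@](C)(O[Si](CC)(CC)CC)CCO[Si](CC)(CC)CC)C1(C)C | intermediate
10 | (6S)-5,5-dimethyl-6-[(3R)-3-methyl-3,5-bis(triethylsilyloxy)pentyl]-4-(triisopropylsilyloxy)cyclohex-3-en-1-one | CC(C)[Si](C(C)C)(C(C)C)OC1=CCC(=O)[C@@H](CC[C@@](C)(O[Si](CC)(CC)CC)CCO[Si](CC)(CC)CC)C1(C)C | intermediate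
11 | (1R,6S)-1,5,5-trimethyl-6-[(3R)-3-methyl-3,5-bis(triethylsilyloxy)pentyl]-4-(triisopropylsilyloxy)cyclohex-3-en-1-ol | CC(C)[Si](C(C)C)(C(C)C)OC1=CC[C@@](C)(O)[C@@H](CC[C@@](C)(O[Si](CC)(CC)CC)CCO[Si](CC)(CC)CC)C1(C)C | intermediate
12 | (3S,4R)-3-[(3R)-3,5-dihydroxy-3-methylpentyl]-4-hydroxy-2,2,4-trimethylcyclohexan-1-one | O=C1CC[C@@](C)(O)[C@@H](CC[C@@](C)(O)CCO)C1(C)C | intermediate
13 | (1R,2S,4R)-2-[(3R)-3,5-dihydroxy-3-methylpentyl]-1,3,3-trimethylcyclohexane-1,4-diol | O[C@@H]1CC[C@@](C)(O)[C@@H](CC[C@@](C)(O)CCO)C1(C)C | intermediate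
14 | umbelliferone, 7-hydroxy-2H-chromen-2-one | Oc1ccc2ccc(=O)oc2c1 | starting material
15 | 7-{[(3R)-5-[(1S,3R,6R)-3,6-dihydroxy-2,2,6-trimethylcyclohexyl]-3-hydroxy-3-methylpentyl]oxy}-2H-chromen-2-one | O[C@@H]1CC[C@@](C)(O)[C@@H](CC[C@@](C)(O)CCOc2ccc3ccc(=O)oc3c2)C1(C)C | intermediate
16 | (1R,3S,4R)-4-hydroxy-3-{(3R)-3-hydroxy-3-methyl-5-[(2-oxo-2H-chromen-7-yl)oxy]pentyl}-2,2,4-trimethylcyclohexyl acetate | CC(=O)O[C@@H]1CC[C@@](C)(O)[C@@H](CC[C@@](C)(O)CCOc2ccc3ccc(=O)oc3c2)C1(C)C | target

**Step count.** Total: 11 steps. Longest linear sequence: 10 steps (1 to 16 through steps 1, 2, 3 and 5 to 11).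

**Steps most likely to fail**

Step 5. The hindered, terminally disubstituted diene may add 1,2 to the bound formyl group (Mukaiyama aldol pathway), may stop after the first C–C bond, or may be poorly discriminated by the catalyst; if only the sense of induction is reversed, the enantiomeric catalyst is used. The fallback replaces catalyst control by auxiliary control and the aldehyde by a chelating imide. Starting from 3, ozonolysis (O3, CH2Cl2, −78 °C; then PPh3) should give (4R)-4-methyl-4,6-bis(triethylsilyloxy)hexanal F1. Horner–Wadsworth–Emmons olefination with diethyl {2-[(4S)-4-benzyl-2-oxo-1,3-oxazolidin-3-yl]-2-oxoethyl}phosphonate (LiCl, i-Pr2NEt, MeCN) should give the E N-enoyl oxazolidinone F2. Cycloaddition with 7 promoted by Et2AlCl (CH2Cl2, −78 °C), in which the chelated imide cannot undergo 1,2-addition and the benzyl group blocks the Si face of the β-carbon, should give the cycloadduct imide F3. LiBH4 (Et2O, −10 °C) should give the primary alcohol F4 with release of the auxiliary, and Dess–Martin oxidation (NaHCO3, CH2Cl2) rejoins the route at aldehyde 8.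

Step 6. Enamine formation at the hindered formyl group may be incomplete, singlet oxygen may attack the silyl enol ether in an ene reaction, or the amine may cause epimerisation next to the new ketone and migration of the enol ether double bond into conjugation. The fallback goes through the carboxylic acid. From 8, Pinnick oxidation (NaClO2, NaH2PO4, 2-methylbut-2-ene, t-BuOH/H2O) should give the carboxylic acid F5. Its dianion (LDA, 2.2 equiv, THF, −78 °C) is oxygenated with O2 to the α-hydroperoxy acid F6, which on warming with Me2NCH(OMe)2 loses carbon dioxide and water (oxidative decarboxylation) and rejoins the route at ketone 10.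

Step 9. Facial selectivity of hydride delivery may be poor, because the axial methyl next to the carbonyl group also hinders equatorial approach, so that the equatorial epimer may form. The fallback uses hydroxyl-directed hydrogenation of the enol ether instead of ketone reduction. From 11, [Ir(cod)(PCy3)(py)]PF6 (5 mol%), H2 (1 atm), CH2Cl2 should deliver hydrogen to the enol ether from the face of the tertiary hydroxyl, which places the silyloxy group trans to that hydroxyl and gives the saturated silyl ether F7. HF·pyridine (THF) then removes all three silyl groups and rejoins the route at tetraol 13, bypassing steps 8 and 9.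

**Further compounds**

F1 | step 5 | (4R)-4-methyl-4,6-bis(triethylsilyloxy)hexanal | O=CCC[C@@](C)(O[Si](CC)(CC)CC)CCO[Si](CC)(CC)CC
F2 | step 5 | (4S)-4-benzyl-3-[(2E,6R)-6-methyl-6,8-bis(triethylsilyloxy)oct-2-enoyl]-1,3-oxazolidin-2-one | O=C(/C=C/CC[C@@](C)(O[Si](CC)(CC)CC)CCO[Si](CC)(CC)CC)N1[C@@H](Cc2ccccc2)COC1=O
F3 | step 5 | (4S)-4-benzyl-3-{[(1S,6R)-5,5-dimethyl-6-[(3R)-3-methyl-3,5-bis(triethylsilyloxy)pentyl]-4-(triisopropylsilyloxy)cyclohex-3-en-1-yl]carbonyl}-1,3-oxazolidin-2-one | CC(C)[Si](C(C)C)(C(C)C)OC1=CC[C@H](C(=O)N2[C@@H](Cc3ccccc3)COC2=O)[C@@H](CC[C@@](C)(O[Si](CC)(CC)CC)CCO[Si](CC)(CC)CC)C1(C)C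
F4 | step 5 | [(1S,6R)-5,5-dimethyl-6-[(3R)-3-methyl-3,5-bis(triethylsilyloxy)pentyl]-4-(triisopropylsilyloxy)cyclohex-3-en-1-yl]methanol | CC(C)[Si](C(C)C)(C(C)C)OC1=CC[C@H](CO)[C@@H](CC[C@@](C)(O[Si](CC)(CC)CC)CCO[Si](CC)(CC)CC)C1(C)C
F5 | step 6 | (1S,6R)-5,5-dimethyl-6-[(3R)-3-methyl-3,5-bis(triethylsilyloxy)pentyl]-4-(triisopropylsilyloxy)cyclohex-3-ene-1-carboxylic acid | CC(C)[Si](C(C)C)(C(C)C)OC1=CC[C@H](C(=O)O)[C@@H](CC[C@@](C)(O[Si](CC)(CC)CC)CCO[Si](CC)(CC)CC)C1(C)C
F6 | step 6 | (1S,6S)-1-hydroperoxy-5,5-dimethyl-6-[(3R)-3-methyl-3,5-bis(triethylsilyloxy)pentyl]-4-(triisopropylsilyloxy)cyclohex-3-ene-1-carboxylic acid | CC(C)[Si](C(C)C)(C(C)C)OC1=CC[C@@](OO)(C(=O)O)[C@@H](CC[C@@](C)(O[Si](CC)(CC)CC)CCO[Si](CC)(CC)CC)C1(C)C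
F7 | step 9 | (1R,2S,4R)-1,3,3-trimethyl-2-[(3R)-3-methyl-3,5-bis(triethylsilyloxy)pentyl]-4-(triisopropylsilyloxy)cyclohexan-1-ol | CC(C)[Si](C(C)C)(C(C)C)O[C@@H]1CC[C@@](C)(O)[C@@H](CC[C@@](C)(O[Si](CC)(CC)CC)CCO[Si](CC)(CC)CC)C1(C)C
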